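## Retrosynthetic overview

1. **Feature.** Ring A (C4a, C5, C6, C7, C8, C8a) is a pentasubstituted phloroglucinol. It carries oxygen on C5, C7 and C8a, the heptanoid chain on C8, and carbonyl carbon C4 on C4a. C4 lies between the C5 and C8a oxygens, so only closure of ring C through the C8a oxygen (next to C8) puts the chain at C8 and not at C6.
2. **Endgame.** Benzyl, silyl and ketal groups come off last. The 3-OH comes from dioxirane oxidation of the flavone C2=C3 bond. Ring C comes from 6-endo closure of the free C8a–OH onto an alkynone whose C4 is attached to C4a by phenol-directed formylation.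
3. **Key disconnection.** Ring A is cut into siloxyalkyne 23 (C7 and C8, with the chiral chain) and 3-(benzyloxy)cyclobutenone 26 (C8a, C6, C5, C4a). The vinylketene benzannulation delivers the oxygens already distinguished: OH on C8a, OSi(iPr)3 on C7, OBn on C5.
4. **Chain.** 23 comes from ester 20 by ynolate homologation with retention. The single stereocentre comes from Evans alkylation of a vanillin-derived 4-arylbutanoyl oxazolidinone with tert-butyl bromoacetate, whose ester carbon becomes the phenethyl ketone.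
5. **Ring order.** Ring A forms in step 13 and ring C in step 17. Ring B and the two chain arenes are bought.

Key step: step 13

Remark: CIP analysis of the given SMILES gives (R) at the chain carbon bonded to C8 (C8 aryl > CH2C=O > CH2CH2Ar > H); 14, 24 and 33 are taken as purchasable.

Shorthand in names: "ketal chain" = (2R)-4-[4-(benzyloxy)-3-methoxyphenyl]-1-[2-(2-phenylethyl)-1,3-dioxolan-2-yl]butan-2-yl. "Keto chain" = (3R)-1-[4-(benzyloxy)-3-methoxyphenyl]-5-oxo-7-phenylheptan-3-yl.

## Route

Step 1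
Reactants: 1 vanillin
Product: 2 4-(benzyloxy)-3-methoxybenzaldehyde
Conditions: BnBr, K2CO3, DMF, rt to 50 °C
Reagents that add atoms: benzyl bromide BrCc1ccccc1
Why: Williamson ether synthesis on the acidic para-formyl phenol installs a group that tolerates every later base, acid and thermal stage and leaves in the last step together with the C5 benzyl ether.

Step 2
Reactants: 2 4-(benzyloxy)-3-methoxybenzaldehyde; 3 (2-carboxyethyl)triphenylphosphonium bromide
Product: 5 (E)-4-[4-(benzyloxy)-3-methoxyphenyl]but-3-enoic acid, via phosphonium ylide carboxylate 4 (not isolated)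
Conditions: 3, KOtBu (2.2 equiv), THF, 0 °C; then 2, 0 °C to rt; aq HCl
Reagents that add atoms: none
Why: Wittig olefination with the carboxylate-bearing ylide adds the three missing chain carbons in one operation, and the alkene geometry does not matter because the double bond is saturated next.

Step 3
Reactants: 5 (E)-4-[4-(benzyloxy)-3-methoxyphenyl]but-3-enoic acid
Product: 6 4-[4-(benzyloxy)-3-methoxyphenyl]butanoic acid
Conditions: H2 (3 atm), RhCl(PPh3)3 (3 mol %), PhMe–EtOH, 40 °C
Reagents that add atoms: none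
Why: Homogeneous hydrogenation with RhCl(PPh3)3 saturates the disubstituted styrene-type alkene but has no hydrogenolysis activity, so the aryl benzyl ether stays.

Step 4
Reactants: 6 4-[4-(benzyloxy)-3-methoxyphenyl]butanoic acid; 7 (S)-4-benzyl-1,3-oxazolidin-2-one
Product: 9 (4S)-4-benzyl-3-{4-[4-(benzyloxy)-3-methoxyphenyl]butanoyl}-1,3-oxazolidin-2-one, via mixed pivalic anhydride 8 (not isolated)
Conditions: t-BuCOCl, Et3N, THF, −20 °C; then LiCl, 7, −20 °C to rt
Reagents that add atoms: none
Why: N-acylation of the oxazolidinone by a mixed anhydride with LiCl activation should succeed because the nucleophile attacks the less hindered carbonyl of 8.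

Step 5
Reactants: 9 (4S)-4-benzyl-3-{4-[4-(benzyloxy)-3-methoxyphenyl]butanoyl}-1,3-oxazolidin-2-one; 10 tert-butyl bromoacetate
Product: 12 tert-butyl (3R)-3-{[(4S)-4-benzyl-2-oxo-1,3-oxazolidin-3-yl]carbonyl}-5-[4-(benzyloxy)-3-methoxyphenyl]pentanoate, via sodium Z-enolate 11 (not isolated)
Conditions: NaN(SiMe3)2, THF, −78 °C; then 10, −78 to −30 °C
Reagents that add atoms: none
Why: In this Evans asymmetric alkylation the C4 benzyl group of the (S)-auxiliary shields one face of the sodium-chelated Z-enolate, so the reactive bromoacetate enters from the other face and sets the (R) centre that later bonds to C8.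

Step 6
Reactants: 12 tert-butyl ester imide
Product: 13 (3R)-3-{[(4S)-4-benzyl-2-oxo-1,3-oxazolidin-3-yl]carbonyl}-5-[4-(benzyloxy)-3-methoxyphenyl]pentanoic acid
Conditions: CF3CO2H–CH2Cl2 (1:4), 0 °C to rt
Reagents that add atoms: none
Why: Acidolysis of the tert-butyl ester, with loss of the tert-butyl cation as isobutene, frees the acid while the imide and the aryl benzyl ether tolerate dilute trifluoroacetic acid at or below room temperature.

Step 7
Reactants: 13 imide acid; 14 phenethylzinc bromide (0.5 M in THF)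
Product: 16 (4S)-4-benzyl-3-[(2R)-2-{2-[4-(benzyloxy)-3-methoxyphenyl]ethyl}-4-oxo-6-phenylhexanoyl]-1,3-oxazolidin-2-one, via acid chloride 15 (not isolated)
Conditions: (COCl)2, cat. DMF, CH2Cl2, 0 °C to rt, concentrate; then 14, Pd(PPh3)4 (5 mol %), THF, 0 °C to rt
Reagents that add atoms: none
Why: In this Negishi-type acylation the acyl chloride adds oxidatively to zerovalent palladium, and transmetalation from the mild alkylzinc followed by fast acyl–alkyl reductive elimination gives the ketone without over-addition or attack on the imide.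

Step 8
Reactants: 16 keto imide
Product: 17 (4S)-4-benzyl-3-[(2R)-4-[4-(benzyloxy)-3-methoxyphenyl]-2-{[2-(2-phenylethyl)-1,3-dioxolan-2-yl]methyl}butanoyl]-1,3-oxazolidin-2-one
Conditions: Me3SiOCH2CH2OSiMe3, Me3SiOTf (5 mol %), CH2Cl2, −78 to −20 °C; pyridine quench
Reagents that add atoms: 1,2-bis(trimethylsilyloxy)ethane C[Si](C)(C)OCCO[Si](C)(C)C
Why: Noyori ketalisation is driven by formation of hexamethyldisiloxane, runs cold and aprotic so the gamma-keto imide cannot enol-lactonise, and masks the ketone against the organolithium steps ahead.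

Step 9
Reactants: 17 ketal imide
Product: 19 (2R)-4-[4-(benzyloxy)-3-methoxyphenyl]-2-{[2-(2-phenylethyl)-1,3-dioxolan-2-yl]methyl}butanoic acid, via peroxy acid 18 (not isolated)
Conditions: LiOH, 30% H2O2, THF–H2O, 0 °C; Na2SO3; cold 0.5 M HCl to pH 4
Reagents that add atoms: hydrogen peroxide OO
Why: In this hydroperoxide cleavage of the Evans imide, the small alpha-effect nucleophile LiOOH attacks the exocyclic carbonyl selectively and is too weakly basic to epimerise the alpha centre, and sulfite then reduces 18 to the acid.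

Step 10
Reactants: 19 ketal acid
Product: 20 methyl (2R)-4-[4-(benzyloxy)-3-methoxyphenyl]-2-{[2-(2-phenylethyl)-1,3-dioxolan-2-yl]methyl}butanoate
Conditions: MeI, K2CO3, DMF, rt
Reagents that add atoms: iodomethane CI
Why: SN2 O-alkylation of the carboxylate forms the ester without involving the alpha C–H bond, so the stereocentre is preserved.

Step 11
Reactants: 20 methyl ester
Product: 23 {[(3R)-5-[4-(benzyloxy)-3-methoxyphenyl]-3-{[2-(2-phenylethyl)-1,3-dioxolan-2-yl]methyl}pent-1-yn-1-yl]oxy}tri(propan-2-yl)silane, via lithium dibromoenolate 21 (not isolated), via lithium ynolate 22 (not isolated)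
Conditions: CH2Br2, lithium 2,2,6,6-tetramethylpiperidide, THF, −78 °C; add 20; LiN(SiMe3)2, −78 to −20 °C; n-BuLi (titrated), −78 °C to rt; iPr3SiOTf, −78 to 0 °C
Reagents that add atoms: dibromomethane BrCBr; triisopropylsilyl trifluoromethanesulfonate CC(C)[Si](OS(=O)(=O)C(F)(F)F)(C(C)C)C(C)C
Why: This is a Kowalski ester homologation halted at the ynolate, in which LiCHBr2 consumes the ester at −78 °C as a tetrahedral adduct (which guards the alpha C–H), bromine–lithium exchange on 21 triggers a 1,2-shift of the secondary alkyl group with retention of configuration to give 22, and the bulky silyl triflate traps 22 on oxygen.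

Step 12
Reactants: 24 3-ethoxycyclobut-2-en-1-one; 25 benzyl alcohol
Product: 26 3-(benzyloxy)cyclobut-2-en-1-one
Conditions: 25 (1.5 equiv), pyridinium p-toluenesulfonate (5 mol %), PhMe, 35 °C, reduced pressure (EtOH removed)
Reagents that add atoms: none
Why: Acid-catalysed addition–elimination at C3 (transetherification of a vinylogous ester) is pulled to the benzyl ether by removal of the more volatile ethanol and runs well below the temperature at which the four-membered ring opens.

Step 13
Reactants: 23 chain-bearing triisopropylsiloxyalkyne; 26 3-(benzyloxy)cyclobut-2-en-1-one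
Product: 31 5-(benzyloxy)-2-(ketal chain)-3-[(triisopropylsilyl)oxy]phenol, via vinylketene 27 (not isolated), via 4-vinylcyclobutenone 28 (not isolated), via dienylketene 29 (not isolated), via cyclohexadienone 30 (not isolated)
Conditions: 23 in PhMe, 80 °C, 26 (1.3 equiv) added over 3 h; then 110 °C, Ar
Reagents that add atoms: none
Why: This is a Danheiser benzannulation: 26 opens by four-electron conrotatory electrocyclic cleavage of its C1–C4 bond to vinylketene 27, and the nucleophilic, chain-bearing carbon of 23 attacks the ketene carbonyl carbon in a [2+2] cycloaddition that forms C8–C8a and C6–C7 and gives 28. A second four-electron opening breaks the old C1–C2 bond (C8a–C6) to give dienylketene 29, and ring A closes by six-electron disrotatory electrocyclisation between the ketene carbon and the terminal methylene, which re-forms the C4a–C8a bond lost in the first opening; tautomerisation of 30 then gives phenol 31. The closest known cases are cyclobutenone annulations of secondary-alkyl triisopropylsiloxyalkynes to 2-alkylresorcinol monosilyl ethers, and the 3-alkoxy group on the four-membered ring is the less common variable. No lasting stereocentre is created (C4 of 28 disappears on ring opening), and the existing centre has no pathway for inversion under neutral heating. The selectivity needed is regiochemical and is fixed by the O–C≡C polarisation of 23, which places the chain between the free C8a hydroxyl and the C7 silyl ether and leaves the benzyl ether on C5. Slow addition of 26 keeps the ketene dilute, which holds back its dimerisation and its acylation of 31.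

Step 14
Reactants: 31 benzannulation phenol
Product: 32 6-(benzyloxy)-2-hydroxy-3-(ketal chain)-4-[(triisopropylsilyl)oxy]benzaldehyde
Conditions: MgCl2, Et3N, (CH2O)n, THF, reflux
Reagents that add atoms: formaldehyde (as paraformaldehyde) C=O
Why: In the Casnati–Skattebøl ortho-formylation formaldehyde is delivered inside the magnesium phenoxide chelate, so only C4a (the one free position ortho to the C8a hydroxyl) reacts, a second formaldehyde accepts hydride to give the aldehyde, and the amine-buffered medium spares the ketal, silyl and benzyl groups.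

Step 15
Reactants: 32 salicylaldehyde; 33 lithium phenylacetylide (1.0 M in THF)
Product: 34 3-(benzyloxy)-2-(1-hydroxy-3-phenylprop-2-yn-1-yl)-6-(ketal chain)-5-[(triisopropylsilyl)oxy]phenol (both carbinol epimers)
Conditions: 33 (3 equiv), THF, −78 to 0 °C; aq NH4Cl
Reagents that add atoms: none
Why: After one equivalent is spent on the phenol, the slim alkynyllithium undergoes 1,2-addition to the flanked aldehyde, and the uncontrolled carbinol centre is erased in step 16.

Step 16
Reactants: 34 propargylic alcohol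
Product: 35 1-{6-(benzyloxy)-2-hydroxy-3-(ketal chain)-4-[(triisopropylsilyl)oxy]phenyl}-3-phenylprop-2-yn-1-one
Conditions: activated MnO2, CH2Cl2, rt
Reagents that add atoms: none
Why: Heterogeneous MnO2 oxidation is selective for the benzylic–propargylic alcohol under neutral conditions and completes the net phenol-directed acylation of C4a.

Step 17
Reactants: 35 ortho-hydroxyaryl alkynone
Product: 36 5-(benzyloxy)-8-(ketal chain)-2-phenyl-7-[(triisopropylsilyl)oxy]-4H-chromen-4-one
Conditions: DMAP (20 mol %), DMF, 35 °C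
Reagents that add atoms: none
Why: In this nucleophile-catalysed 6-endo oxa-Michael cyclisation DMAP adds to the alkynone beta carbon and the C8a phenoxide displaces it there to form O1–C2, which excludes 5-exo aurone formation and any closure through the benzylated C5 oxygen, and which is preferred to alkaline peroxide treatment of a 6'-benzyloxychalcone because such chalcones tend toward aurones and hydroxide would strip the silyl ether.

Step 18
Reactants: 36 flavone
Product: 39 5-(benzyloxy)-3-hydroxy-8-(keto chain)-2-phenyl-7-[(triisopropylsilyl)oxy]-4H-chromen-4-one, via flavone epoxide 37 (not isolated), via flavonol ketal 38 (not isolated)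
Conditions: dimethyldioxirane (acetone solution), CH2Cl2, 0 °C, concentrate; then TsOH·H2O (20 mol %), acetone–H2O, rt
Reagents that add atoms: dimethyldioxirane CC1(C)OO1; water O
Why: Dioxirane epoxidation of the flavone C2=C3 bond and acid-induced opening of 37 at C2 with loss of H3 is the established flavone-to-flavonol conversion, and the same acid in wet acetone hydrolyses the dioxolane while C7 is still silylated, so no neighbouring phenol can add to the freed ketone.

Step 19
Reactants: 39 silylated flavonol ketone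
Product: 40 5-(benzyloxy)-3,7-dihydroxy-8-(keto chain)-2-phenyl-4H-chromen-4-one
Conditions: Bu4NF, AcOH, THF, 0 °C
Reagents that add atoms: none
Why: Fluoride cleaves the aryl silyl ether, and acetic acid buffering protonates the C7 phenoxide at once, so base-induced retro-Michael loss of the chain, the only pathway that could erode the stereocentre, is avoided.

Step 20
Reactants: 40 bis(benzyl) ether
Product: 41 3,5,7-trihydroxy-8-[(3R)-1-(4-hydroxy-3-methoxyphenyl)-5-oxo-7-phenylheptan-3-yl]-2-phenyl-4H-chromen-4-one (target)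
Conditions: H2 (1 atm), Pd/C (10%), EtOAc–MeOH, rt
Reagents that add atoms: none
Why: Catalytic hydrogenolysis removes both aryl benzyl ethers under neutral conditions to which the flavonol double bond, the dialkyl ketone and the benzylic C–C bonds are inert.

## Compound list

1 | vanillin | COc1cc(C=O)ccc1O | starting material
2 | 4-(benzyloxy)-3-methoxybenzaldehyde | COc1cc(C=O)ccc1OCc1ccccc1 | intermediate
3 | (2-carboxyethyl)triphenylphosphonium bromide | OC(=O)CC[P+](c1ccccc1)(c1ccccc1)c1ccccc1.[Br-] | starting material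
4 | potassium 3-(triphenylphosphoranylidene)propanoate | [K+].[O-]C(=O)CC=P(c1ccccc1)(c1ccccc1)c1ccccc1 | intermediate (not isolated)
5 | (E)-4-[4-(benzyloxy)-3-methoxyphenyl]but-3-enoic acid | COc1cc(/C=C/CC(=O)O)ccc1OCc1ccccc1 | intermediate
6 | 4-[4-(benzyloxy)-3-methoxyphenyl]butanoic acid | COc1cc(CCCC(=O)O)ccc1OCc1ccccc1 | intermediate
7 | (S)-4-benzyl-1,3-oxazolidin-2-one | O=C1N[C@@H](Cc2ccccc2)CO1 | starting material
8 | 4-[4-(benzyloxy)-3-methoxyphenyl]butanoic pivalic anhydride | COc1cc(CCCC(=O)OC(=O)C(C)(C)C)ccc1OCc1ccccc1 | intermediate (not isolated)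
9 | (4S)-4-benzyl-3-{4-[4-(benzyloxy)-3-methoxyphenyl]butanoyl}-1,3-oxazolidin-2-one | COc1cc(CCCC(=O)N2[C@@H](Cc3ccccc3)COC2=O)ccc1OCc1ccccc1 | intermediate
10 | tert-butyl bromoacetate | CC(C)(C)OC(=O)CBr | starting material
11 | sodium (Z)-enolate of 9 | COc1cc(CC/C=C(\[O-])N2[C@@H](Cc3ccccc3)COC2=O)ccc1OCc1ccccc1.[Na+] | intermediate (not isolated)
12 | tert-butyl (3R)-3-{[(4S)-4-benzyl-2-oxo-1,3-oxazolidin-3-yl]carbonyl}-5-[4-(benzyloxy)-3-methoxyphenyl]pentanoate | COc1cc(CC[C@H](CC(=O)OC(C)(C)C)C(=O)N2[C@@H](Cc3ccccc3)COC2=O)ccc1OCc1ccccc1 | intermediate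
13 | (3R)-3-{[(4S)-4-benzyl-2-oxo-1,3-oxazolidin-3-yl]carbonyl}-5-[4-(benzyloxy)-3-methoxyphenyl]pentanoic acid | COc1cc(CC[C@H](CC(=O)O)C(=O)N2[C@@H](Cc3ccccc3)COC2=O)ccc1OCc1ccccc1 | intermediate
14 | phenethylzinc bromide | Br[Zn]CCc1ccccc1 | starting material
15 | acid chloride of 13 | COc1cc(CC[C@H](CC(=O)Cl)C(=O)N2[C@@H](Cc3ccccc3)COC2=O)ccc1OCc1ccccc1 | intermediate (not isolated)
16 | (4S)-4-benzyl-3-[(2R)-2-{2-[4-(benzyloxy)-3-methoxyphenyl]ethyl}-4-oxo-6-phenylhexanoyl]-1,3-oxazolidin-2-one | COc1cc(CC[C@H](CC(=O)CCc2ccccc2)C(=O)N2[C@@H](Cc3ccccc3)COC2=O)ccc1OCc1ccccc1 | intermediate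
17 | (4S)-4-benzyl-3-[(2R)-4-[4-(benzyloxy)-3-methoxyphenyl]-2-{[2-(2-phenylethyl)-1,3-dioxolan-2-yl]methyl}butanoyl]-1,3-oxazolidin-2-one | COc1cc(CC[C@H](CC2(CCc3ccccc3)OCCO2)C(=O)N2[C@@H](Cc3ccccc3)COC2=O)ccc1OCc1ccccc1 | intermediate
18 | (2R)-4-[4-(benzyloxy)-3-methoxyphenyl]-2-{[2-(2-phenylethyl)-1,3-dioxolan-2-yl]methyl}butaneperoxoic acid | COc1cc(CC[C@H](CC2(CCc3ccccc3)OCCO2)C(=O)OO)ccc1OCc1ccccc1 | intermediate (not isolated)
19 | (2R)-4-[4-(benzyloxy)-3-methoxyphenyl]-2-{[2-(2-phenylethyl)-1,3-dioxolan-2-yl]methyl}butanoic acid | COc1cc(CC[C@H](CC2(CCc3ccccc3)OCCO2)C(=O)O)ccc1OCc1ccccc1 | intermediate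
20 | methyl (2R)-4-[4-(benzyloxy)-3-methoxyphenyl]-2-{[2-(2-phenylethyl)-1,3-dioxolan-2-yl]methyl}butanoate | COc1cc(CC[C@H](CC2(CCc3ccccc3)OCCO2)C(=O)OC)ccc1OCc1ccccc1 | intermediate
21 | lithium enolate of the (R)-alpha,alpha-dibromomethyl ketone derived from 20 | COc1cc(CC[C@H](CC2(CCc3ccccc3)OCCO2)C([O-])=C(Br)Br)ccc1OCc1ccccc1.[Li+] | intermediate (not isolated)
22 | lithium (3R)-5-[4-(benzyloxy)-3-methoxyphenyl]-3-{[2-(2-phenylethyl)-1,3-dioxolan-2-yl]methyl}pent-1-yn-1-olate | COc1cc(CC[C@H](CC2(CCc3ccccc3)OCCO2)C#C[O-])ccc1OCc1ccccc1.[Li+] | intermediate (not isolated)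
23 | {[(3R)-5-[4-(benzyloxy)-3-methoxyphenyl]-3-{[2-(2-phenylethyl)-1,3-dioxolan-2-yl]methyl}pent-1-yn-1-yl]oxy}tri(propan-2-yl)silane | COc1cc(CC[C@H](CC2(CCc3ccccc3)OCCO2)C#CO[Si](C(C)C)(C(C)C)C(C)C)ccc1OCc1ccccc1 | intermediate (key precursor)
24 | 3-ethoxycyclobut-2-en-1-one | CCOC1=CC(=O)C1 | starting material
25 | benzyl alcohol | OCc1ccccc1 | starting material
26 | 3-(benzyloxy)cyclobut-2-en-1-one | O=C1C=C(OCc2ccccc2)C1 | intermediate (key precursor)
27 | 3-(benzyloxy)buta-1,3-dien-1-one | C=C(OCc1ccccc1)C=C=O | intermediate (not isolated)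
28 | 4-[1-(benzyloxy)ethenyl]-2-(ketal chain)-3-[(triisopropylsilyl)oxy]cyclobut-2-en-1-one (both C4 epimers) | COc1cc(CC[C@H](CC2(CCc3ccccc3)OCCO2)C2=C(O[Si](C(C)C)(C(C)C)C(C)C)C(C(=C)OCc3ccccc3)C2=O)ccc1OCc1ccccc1 | intermediate (not isolated)
29 | 5-(benzyloxy)-2-(ketal chain)-3-[(triisopropylsilyl)oxy]hexa-1,3,5-trien-1-one | COc1cc(CC[C@H](CC2(CCc3ccccc3)OCCO2)C(=C=O)/C(O[Si](C(C)C)(C(C)C)C(C)C)=C\C(=C)OCc2ccccc2)ccc1OCc1ccccc1 | intermediate (not isolated)
30 | 5-(benzyloxy)-2-(ketal chain)-3-[(triisopropylsilyl)oxy]cyclohexa-2,4-dien-1-one | COc1cc(CC[C@H](CC2(CCc3ccccc3)OCCO2)C2=C(O[Si](C(C)C)(C(C)C)C(C)C)C=C(OCc3ccccc3)CC2=O)ccc1OCc1ccccc1 | intermediate (not isolated)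
31 | 5-(benzyloxy)-2-(ketal chain)-3-[(triisopropylsilyl)oxy]phenol | COc1cc(CC[C@H](CC2(CCc3ccccc3)OCCO2)c2c(O)cc(OCc3ccccc3)cc2O[Si](C(C)C)(C(C)C)C(C)C)ccc1OCc1ccccc1 | intermediate (key product)
32 | 6-(benzyloxy)-2-hydroxy-3-(ketal chain)-4-[(triisopropylsilyl)oxy]benzaldehyde | COc1cc(CC[C@H](CC2(CCc3ccccc3)OCCO2)c2c(O)c(C=O)c(OCc3ccccc3)cc2O[Si](C(C)C)(C(C)C)C(C)C)ccc1OCc1ccccc1 | intermediate
33 | lithium phenylacetylide | [Li]C#Cc1ccccc1 | starting material
34 | 3-(benzyloxy)-2-(1-hydroxy-3-phenylprop-2-yn-1-yl)-6-(ketal chain)-5-[(triisopropylsilyl)oxy]phenol | COc1cc(CC[C@H](CC2(CCc3ccccc3)OCCO2)c2c(O)c(C(O)C#Cc3ccccc3)c(OCc3ccccc3)cc2O[Si](C(C)C)(C(C)C)C(C)C)ccc1OCc1ccccc1 | intermediate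
35 | 1-{6-(benzyloxy)-2-hydroxy-3-(ketal chain)-4-[(triisopropylsilyl)oxy]phenyl}-3-phenylprop-2-yn-1-one | COc1cc(CC[C@H](CC2(CCc3ccccc3)OCCO2)c2c(O)c(C(=O)C#Cc3ccccc3)c(OCc3ccccc3)cc2O[Si](C(C)C)(C(C)C)C(C)C)ccc1OCc1ccccc1 | intermediate
36 | 5-(benzyloxy)-8-(ketal chain)-2-phenyl-7-[(triisopropylsilyl)oxy]-4H-chromen-4-one | COc1cc(CC[C@H](CC2(CCc3ccccc3)OCCO2)c2c(O[Si](C(C)C)(C(C)C)C(C)C)cc(OCc3ccccc3)c3c(=O)cc(-c4ccccc4)oc23)ccc1OCc1ccccc1 | intermediate
37 | 2,3-epoxide of 36 (both faces) | COc1cc(CC[C@H](CC2(CCc3ccccc3)OCCO2)c2c(O[Si](C(C)C)(C(C)C)C(C)C)cc(OCc3ccccc3)c3c2OC2(c4ccccc4)OC2C3=O)ccc1OCc1ccccc1 | intermediate (not isolated)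
38 | 5-(benzyloxy)-3-hydroxy-8-(ketal chain)-2-phenyl-7-[(triisopropylsilyl)oxy]-4H-chromen-4-one | COc1cc(CC[C@H](CC2(CCc3ccccc3)OCCO2)c2c(O[Si](C(C)C)(C(C)C)C(C)C)cc(OCc3ccccc3)c3c(=O)c(O)c(-c4ccccc4)oc23)ccc1OCc1ccccc1 | intermediate (not isolated)
39 | 5-(benzyloxy)-3-hydroxy-8-(keto chain)-2-phenyl-7-[(triisopropylsilyl)oxy]-4H-chromen-4-one | COc1cc(CC[C@H](CC(=O)CCc2ccccc2)c2c(O[Si](C(C)C)(C(C)C)C(C)C)cc(OCc3ccccc3)c3c(=O)c(O)c(-c4ccccc4)oc23)ccc1OCc1ccccc1 | intermediate
40 | 5-(benzyloxy)-3,7-dihydroxy-8-(keto chain)-2-phenyl-4H-chromen-4-one | COc1cc(CC[C@H](CC(=O)CCc2ccccc2)c2c(O)cc(OCc3ccccc3)c3c(=O)c(O)c(-c4ccccc4)oc23)ccc1OCc1ccccc1 | intermediate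
41 | 3,5,7-trihydroxy-8-[(3R)-1-(4-hydroxy-3-methoxyphenyl)-5-oxo-7-phenylheptan-3-yl]-2-phenyl-4H-chromen-4-one | COc1cc(CC[C@H](CC(=O)CCc2ccccc2)c2c(O)cc(O)c3c(=O)c(O)c(-c4ccccc4)oc23)ccc1O | target

## Step count and risks

- **Total step count:** 20
- **Longest linear sequence:** 19 (steps 1–11 and 13–20; step 12 is a one-step side branch)

### Steps most likely to fail

**Step 13.**
- *What may go wrong:* The branched alkyne may capture the donor-substituted vinylketene too slowly, so that self-condensation of the ketene and O-acylation of the product phenol take over. The alkoxycyclobutenone may also degrade before it opens.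
- *Fallback:* It sets out from 25 and 23 and rejoins at 27, 28 and then 31. It makes the same ketene by elimination instead of ring opening, which separates the cycloaddition from the heating.
  - 25 is exchanged into purchasable ethyl (E)-3-ethoxybut-2-enoate (cat. TsOH, PhMe, ethanol distilled off) to give ethyl (E)-3-(benzyloxy)but-2-enoate F1.
  - Saponification (KOH, aq EtOH, careful acidification) gives (E)-3-(benzyloxy)but-2-enoic acid F2.
  - 1-Chloro-N,N,2-trimethylprop-1-en-1-amine converts F2 under neutral conditions into (E)-3-(benzyloxy)but-2-enoyl chloride F3.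
  - Slow addition of F3 to 23 and iPr2NEt in CH2Cl2 at 0 °C to rt gives 27 by 1,4-dehydrochlorination, at a temperature where cycloadduct 28 can be collected.
  - 28 is then heated alone in toluene and passes through 29 and 30 to 31.

**Step 11.**
- *What may go wrong:* The surplus alkyllithium and amide bases present while the carbenoid rearranges may metalate the benzylic CH2 of the aryl benzyl ether and start a Wittig rearrangement. Competing enolisation of the ester may erode the stereocentre. Silylation may also drift from oxygen to carbon.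
- *Fallback:* It sets out from 17 and rejoins at 22 and then 23. It replaces the carbenoid shift by oxygen transfer to an acetylide and needs only an amide base.
  - LiBH4 (Et2O, MeOH, 0 °C) releases the auxiliary and gives (2R)-4-[4-(benzyloxy)-3-methoxyphenyl]-2-{[2-(2-phenylethyl)-1,3-dioxolan-2-yl]methyl}butan-1-ol F4.
  - Dess–Martin oxidation (NaHCO3 buffer) gives the corresponding (2R)-butanal F5.
  - Ohira–Bestmann homologation (dimethyl (1-diazo-2-oxopropyl)phosphonate, K2CO3, MeOH, 0 °C) gives 2-{(2R)-2-ethynyl-4-[4-(benzyloxy)-3-methoxyphenyl]butyl}-2-(2-phenylethyl)-1,3-dioxolane F6.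
  - LiN(SiMe3)2 converts F6 into its lithium acetylide F7.
  - Lithium tert-butyl peroxide (from t-BuOOH and LiN(SiMe3)2, THF, −78 to 0 °C) oxidises F7 to ynolate 22, which iPr3SiOTf silylates to 23.

**Step 12.**
- *What may go wrong:* The alcohol may attack the carbonyl group of the strained vinylogous ester and cleave the ring, or acid may cause oligomerisation before the exchange is complete.
- *Fallback:* It sets out from 24 and rejoins at 26. It forms the C–O bond by alkylating the enol oxygen instead of substituting at C3.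
  - Dilute aqueous HCl at rt hydrolyses 24 to cyclobutane-1,3-dione F8, a strongly acidic enol.
  - Mitsunobu reaction of F8 with 25 (PPh3, diisopropyl azodicarboxylate, THF, 0 °C) O-benzylates it to 26.

## Further compounds

F1 | step 13 | ethyl (E)-3-(benzyloxy)but-2-enoate | CCOC(=O)/C=C(\C)OCc1ccccc1
F2 | step 13 | (E)-3-(benzyloxy)but-2-enoic acid | OC(=O)/C=C(\C)OCc1ccccc1
F3 | step 13 | (E)-3-(benzyloxy)but-2-enoyl chloride | ClC(=O)/C=C(\C)OCc1ccccc1
F4 | step 11 | (2R)-4-[4-(benzyloxy)-3-methoxyphenyl]-2-{[2-(2-phenylethyl)-1,3-dioxolan-2-yl]methyl}butan-1-ol | COc1cc(CC[C@H](CC2(CCc3ccccc3)OCCO2)CO)ccc1OCc1ccccc1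
F5 | step 11 | (2R)-4-[4-(benzyloxy)-3-methoxyphenyl]-2-{[2-(2-phenylethyl)-1,3-dioxolan-2-yl]methyl}butanal | COc1cc(CC[C@H](CC2(CCc3ccccc3)OCCO2)C=O)ccc1OCc1ccccc1
F6 | step 11 | 2-{(2R)-2-ethynyl-4-[4-(benzyloxy)-3-methoxyphenyl]butyl}-2-(2-phenylethyl)-1,3-dioxolane | COc1cc(CC[C@H](CC2(CCc3ccccc3)OCCO2)C#C)ccc1OCc1ccccc1
F7 | step 11 | lithium acetylide of F6 | COc1cc(CC[C@H](CC2(CCc3ccccc3)OCCO2)C#C[Li])ccc1OCc1ccccc1
F8 | step 12 | cyclobutane-1,3-dione | O=C1CC(=O)C1
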